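## Retrosynthetic overview

1. Feature: in ring C the bonds O1–C8a and C4–C4a end on two neighbouring carbons of ring A, and C4a has the oxygen-bearing C5 as its other neighbour. A 3-alkoxyaryne takes a nucleophile at the carbon remote from the alkoxy group (C8a) and an electrophile at the carbon beside it (C4a), which is this pattern.
2. Target 22 ⇒ tetrabenzyl ether 21 (hydrogenolysis) ⇒ cut O1–C8a and C4–C4a ⇒ 3,5-bis(benzyloxy)benzyne (ring A, from silyl triflate 7, from phloroglucinol) plus 2-aryl-3-hydroxyacrylate 18, which brings O1, C2, C3, C4 and rings B and D.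
3. 18 ⇒ aldehyde 16 plus ethyl diazoacetate (1,2-aryl shift). 16 ⇒ chromene 12 by Jacobsen–Katsuki epoxidation and hydride opening at C4, which sets the only stereocentre, C3 of ring D.
4. Ring order: rings A and B are bought as arenes, ring D is closed first (step 5, chromene annulation on 2,4-dihydroxybenzaldehyde) and ring C last (step 12).

Key step: step 12

Remark: isoflavone numbering is used for rings A, B and C and chroman numbering for ring D. Compound 18 is a tautomeric system drawn as its hydrogen-bonded Z enol, and its enolate is the species that reacts in step 12.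

## Route

Step 1
Reactants: 1 phloroglucinol (benzene-1,3,5-triol)
Product: 2 3,5-bis(benzyloxy)phenol
Conditions: BnBr (2.0 equiv), K2CO3 (2.2 equiv), DMF, rt; chromatography
Reagents that add atoms: benzyl bromide, BrCc1ccccc1
Why: Williamson ether synthesis with two equivalents of halide in a dipolar aprotic solvent favours O- over C-alkylation and should give the dibenzyl ether as the main part of a statistical mixture, from which the mono- and tribenzyl ethers are separated.

Step 2
Reactants: 2 3,5-bis(benzyloxy)phenol
Product: 3 3,5-bis(benzyloxy)-2-bromophenol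
Conditions: NBS (1.0 equiv), CH2Cl2, −78 °C to 0 °C
Reagents that add atoms: N-bromosuccinimide, O=C1CCC(=O)N1Br
Why: Electrophilic aromatic bromination; the two equivalent positions between OH and OBn are favoured by number and by size over C4 between the two benzyloxy groups, and one equivalent of NBS in the cold should stop at the monobromide.

Step 3
Reactants: 3 3,5-bis(benzyloxy)-2-bromophenol
Product: 4 [3,5-bis(benzyloxy)-2-bromophenoxy]trimethylsilane
Conditions: (Me3Si)2NH, THF, 70 °C; evaporation
Reagents that add atoms: hexamethyldisilazane, C[Si](C)(C)N[Si](C)(C)C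
Why: O-silylation of a phenol with hexamethyldisilazane needs no base and releases only ammonia, so the silyl ether can be carried on after removal of volatiles.

Step 4
Reactants: 4 [3,5-bis(benzyloxy)-2-bromophenoxy]trimethylsilane
Product: 7 3,5-bis(benzyloxy)-2-(trimethylsilyl)phenyl trifluoromethanesulfonate, via aryllithium 5 (not isolated), via lithium phenoxide 6 (not isolated)
Conditions: n-BuLi (1.1 equiv), THF, −78 °C; then Tf2O (1.2 equiv), −78 °C to 0 °C
Reagents that add atoms: trifluoromethanesulfonic anhydride, O=S(=O)(OS(=O)(=O)C(F)(F)F)C(F)(F)F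
Why: Bromine–lithium exchange at −78 °C outruns benzylic deprotonation, aryllithium 5 undergoes the 1,3 O-to-C silyl shift (retro-Brook rearrangement) to phenoxide 6, and triflation of 6 is the standard entry to ortho-silylaryl triflates.

Step 5
Reactants: 8 2,4-dihydroxybenzaldehyde; 9 3-methylbut-2-enal
Product: 11 5-hydroxy-2,2-dimethyl-2H-chromene-6-carbaldehyde, via ortho-quinone methide 10 (not isolated)
Conditions: ethylenediammonium diacetate (10 mol %), xylene, reflux
Reagents that add atoms: none
Why: Formal [3+3] chromene annulation: the iminium ion of the enal condenses at C3 of the resorcinol ring (Knoevenagel type), loss of water gives ortho-quinone methide 10 and an oxa-6π electrocyclisation closes ring D; the 2-hydroxyl stays hydrogen-bonded to the formyl group, so the 4-hydroxyl becomes the ring oxygen and the angular 5-hydroxy-6-formyl isomer should result.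

Step 6
Reactants: 11 5-hydroxy-2,2-dimethyl-2H-chromene-6-carbaldehyde
Product: 12 5-(benzyloxy)-2,2-dimethyl-2H-chromene-6-carbaldehyde
Conditions: BnBr (1.3 equiv), K2CO3, DMF, 60 °C
Reagents that add atoms: benzyl bromide, BrCc1ccccc1
Why: Williamson ether synthesis; warming in DMF overcomes the low reactivity of the chelated phenol, and neither the aldehyde nor the chromene alkene is affected.

Step 7
Reactants: 12 5-(benzyloxy)-2,2-dimethyl-2H-chromene-6-carbaldehyde
Product: 13 (3S,4S)-5-(benzyloxy)-3,4-epoxy-2,2-dimethylchroman-6-carbaldehyde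
Conditions: (S,S)-[N,N'-bis(3,5-di-tert-butylsalicylidene)cyclohexane-1,2-diaminato]MnCl (4 mol %), 4-phenylpyridine N-oxide (20 mol %), aq NaOCl (Na2HPO4 buffer, pH 11.3), CH2Cl2, 0 °C
Reagents that add atoms: sodium hypochlorite, [Na+].[O-]Cl
Why: Jacobsen–Katsuki epoxidation; 2,2-dimethylchromenes with an acceptor para to the ring oxygen are the best substrate class for this catalyst, and the (S,S)-ligand should deliver oxygen to the face that gives the (3S,4S)-epoxide, which sets C3 of ring D.

Step 8
Reactants: 13 (3S,4S)-5-(benzyloxy)-3,4-epoxy-2,2-dimethylchroman-6-carbaldehyde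
Product: 14 (3S)-5-(benzyloxy)-6-(hydroxymethyl)-2,2-dimethylchroman-3-ol
Conditions: LiAlH4 (excess), THF, 0 °C to rt; aqueous NaOH work-up
Reagents that add atoms: none
Why: Hydride reduction; the aldehyde is reduced and the epoxide is opened by SN2 attack at the benzylic C4, which is less hindered than the neopentyl-type C3 beside CMe2, so the C3–O bond is untouched and the (3S) configuration is kept.

Step 9
Reactants: 14 (3S)-5-(benzyloxy)-6-(hydroxymethyl)-2,2-dimethylchroman-3-ol
Product: 15 (3S)-5-(benzyloxy)-3-hydroxy-2,2-dimethylchroman-6-carbaldehyde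
Conditions: activated MnO2 (excess), CH2Cl2, rt
Reagents that add atoms: none
Why: Chemoselective MnO2 oxidation; only the benzylic primary alcohol is activated towards this oxidant, and the saturated secondary carbinol at C3 is left alone.

Step 10
Reactants: 15 (3S)-5-(benzyloxy)-3-hydroxy-2,2-dimethylchroman-6-carbaldehyde
Product: 16 (3S)-3,5-bis(benzyloxy)-2,2-dimethylchroman-6-carbaldehyde
Conditions: BnOC(=NH)CCl3 (2 equiv), TfOH (5 mol %), CH2Cl2–cyclohexane, 0 °C to rt
Reagents that add atoms: benzyl 2,2,2-trichloroacetimidate, N=C(OCc1ccccc1)C(Cl)(Cl)Cl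
Why: Acid-catalysed trichloroacetimidate benzylation avoids an alkoxide next to the aldehyde and forms only the O–benzyl bond, so C3 keeps its configuration.

Step 11
Reactants: 16 (3S)-3,5-bis(benzyloxy)-2,2-dimethylchroman-6-carbaldehyde; 17 ethyl diazoacetate
Product: 18 ethyl (Z)-2-[(3S)-3,5-bis(benzyloxy)-2,2-dimethylchroman-6-yl]-3-hydroxyprop-2-enoate
Conditions: HBF4·OEt2 (15 mol %), CH2Cl2, −78 °C to rt
Reagents that add atoms: none
Why: Acid-catalysed aldehyde–diazoacetate homologation with 1,2-aryl shift and loss of N2; the ortho,para-dioxygenated ring B has a high migratory aptitude, which should favour the 2-aryl-3-hydroxyacrylate over the β-keto ester of a Roskamp-type hydride shift, and the ester alkyl group only serves as the leaving group of step 12.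

Step 12
Reactants: 18 ethyl (Z)-2-[(3S)-3,5-bis(benzyloxy)-2,2-dimethylchroman-6-yl]-3-hydroxyprop-2-enoate; 7 3,5-bis(benzyloxy)-2-(trimethylsilyl)phenyl trifluoromethanesulfonate
Product: 21 5,7-bis(benzyloxy)-3-[(3S)-3,5-bis(benzyloxy)-2,2-dimethylchroman-6-yl]-4H-chromen-4-one, via 3,5-bis(benzyloxy)benzyne 19 (not isolated), via cesium aryl anion 20 (not isolated)
Conditions: 7 (1.5 equiv), CsF (4 equiv), THF, 65 °C
Reagents that add atoms: none
Why: Proposed new method: fluoride attacks the silicon of 7 and triflate leaves to give aryne 19 while fluoride also deprotonates 18; the formyl-derived enolate oxygen adds to the aryne carbon remote from the neighbouring benzyloxy group (future C8a), the charge of aryl anion 20 then sits on the carbon flanked by that electron-withdrawing oxygen (future C4a), and this anion adds to the ester carbonyl and expels ethoxide. The closest known reaction type is the fluoride-induced annulation of arynes with salicylate esters to xanthones (O-arylation, then acyl substitution by the aryl anion), and the new element is an acyclic formylacetate enolate in place of a phenoxide. Ring C closes by a 6-exo-trig addition to the C=O followed by elimination, which needs the aryloxy group and the ester cis on C2=C3, the geometry held by the cesium-chelated U-shaped enolate of the Z enol. No stereocentre is formed, and C3 of ring D is remote from every bond that changes. Two selectivities are needed: O- over C-arylation of the ambident enolate, favoured because the α-carbon is fully substituted and shielded by the ortho-benzyloxy aryl group (carbon attack would have to build a quaternary diaryl centre), and distal addition to the aryne, which follows from the bond-angle distortion and inductive effect of the 3-benzyloxy group. THF is used instead of acetonitrile so that no solvent proton quenches 20 before it cyclises.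

Step 13
Reactants: 21 5,7-bis(benzyloxy)-3-[(3S)-3,5-bis(benzyloxy)-2,2-dimethylchroman-6-yl]-4H-chromen-4-one
Product: 22 5,7-dihydroxy-3-[(3S)-3,5-dihydroxy-2,2-dimethylchroman-6-yl]-4H-chromen-4-one (target)
Conditions: H2 (1 atm), Pd(OH)2/C, THF–MeOH, rt; stopped after uptake of four equivalents of H2
Reagents that add atoms: none
Why: Catalytic hydrogenolysis cleaves the three aryl benzyl ethers and the secondary alkyl benzyl ether at their benzylic C–O bonds, the C3–O bond of ring D is not benzylic and keeps its configuration, and the tetrasubstituted-like C2=C3 bond of the pyranone is reduced much more slowly at one atmosphere.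

## Compound list

1 | phloroglucinol | Oc1cc(O)cc(O)c1 | starting material
2 | 3,5-bis(benzyloxy)phenol | Oc1cc(OCc2ccccc2)cc(OCc2ccccc2)c1 | intermediate
3 | 3,5-bis(benzyloxy)-2-bromophenol | Oc1cc(OCc2ccccc2)cc(OCc2ccccc2)c1Br | intermediate
4 | [3,5-bis(benzyloxy)-2-bromophenoxy]trimethylsilane | C[Si](C)(C)Oc1cc(OCc2ccccc2)cc(OCc2ccccc2)c1Br | intermediate
5 | [2,4-bis(benzyloxy)-6-(trimethylsilyloxy)phenyl]lithium | C[Si](C)(C)Oc1cc(OCc2ccccc2)cc(OCc2ccccc2)c1[Li] | intermediate
6 | lithium 3,5-bis(benzyloxy)-2-(trimethylsilyl)phenoxide | [Li+].[O-]c1cc(OCc2ccccc2)cc(OCc2ccccc2)c1[Si](C)(C)C | intermediate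
7 | 3,5-bis(benzyloxy)-2-(trimethylsilyl)phenyl trifluoromethanesulfonate | C[Si](C)(C)c1c(OCc2ccccc2)cc(OCc2ccccc2)cc1OS(=O)(=O)C(F)(F)F | intermediate
8 | 2,4-dihydroxybenzaldehyde | O=Cc1ccc(O)cc1O | starting material
9 | 3-methylbut-2-enal | CC(C)=CC=O | starting material
10 | 2-hydroxy-3-(3-methylbut-2-enylidene)-4-oxocyclohexa-1,5-diene-1-carbaldehyde (ortho-quinone methide, dienyl chain syn to the ring C=O) | O=C1C=CC(C=O)=C(O)/C1=C/C=C(C)C | intermediate
11 | 5-hydroxy-2,2-dimethyl-2H-chromene-6-carbaldehyde | CC1(C)C=Cc2c(O1)ccc(C=O)c2O | intermediate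
12 | 5-(benzyloxy)-2,2-dimethyl-2H-chromene-6-carbaldehyde | CC1(C)C=Cc2c(O1)ccc(C=O)c2OCc1ccccc1 | intermediate
13 | (3S,4S)-5-(benzyloxy)-3,4-epoxy-2,2-dimethylchroman-6-carbaldehyde | CC1(C)Oc2ccc(C=O)c(OCc3ccccc3)c2[C@@H]3O[C@H]13 | intermediate
14 | (3S)-5-(benzyloxy)-6-(hydroxymethyl)-2,2-dimethylchroman-3-ol | CC1(C)Oc2ccc(CO)c(OCc3ccccc3)c2C[C@@H]1O | intermediate
15 | (3S)-5-(benzyloxy)-3-hydroxy-2,2-dimethylchroman-6-carbaldehyde | CC1(C)Oc2ccc(C=O)c(OCc3ccccc3)c2C[C@@H]1O | intermediate
16 | (3S)-3,5-bis(benzyloxy)-2,2-dimethylchroman-6-carbaldehyde | CC1(C)Oc2ccc(C=O)c(OCc3ccccc3)c2C[C@@H]1OCc1ccccc1 | intermediate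
17 | ethyl diazoacetate | CCOC(=O)C=[N+]=[N-] | starting material
18 | ethyl (Z)-2-[(3S)-3,5-bis(benzyloxy)-2,2-dimethylchroman-6-yl]-3-hydroxyprop-2-enoate | CC1(C)Oc2ccc(/C(=C/O)C(=O)OCC)c(OCc3ccccc3)c2C[C@@H]1OCc1ccccc1 | intermediate
19 | 3,5-bis(benzyloxy)benzyne | C1#CC(OCc2ccccc2)=CC(OCc2ccccc2)=C1 | intermediate
20 | cesium salt of the O-arylated aryl anion, ethyl (Z)-3-[3,5-bis(benzyloxy)-2-cesiophenoxy]-2-[(3S)-3,5-bis(benzyloxy)-2,2-dimethylchroman-6-yl]prop-2-enoate | [Cs+].CC1(C)Oc2ccc(/C(=C/Oc3cc(OCc4ccccc4)cc(OCc4ccccc4)[c-]3)C(=O)OCC)c(OCc3ccccc3)c2C[C@@H]1OCc1ccccc1 | intermediate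
21 | 5,7-bis(benzyloxy)-3-[(3S)-3,5-bis(benzyloxy)-2,2-dimethylchroman-6-yl]-4H-chromen-4-one | CC1(C)Oc2ccc(-c3coc4cc(OCc5ccccc5)cc(OCc5ccccc5)c4c3=O)c(OCc3ccccc3)c2C[C@@H]1OCc1ccccc1 | intermediate
22 | 5,7-dihydroxy-3-[(3S)-3,5-dihydroxy-2,2-dimethylchroman-6-yl]-4H-chromen-4-one | CC1(C)Oc2ccc(-c3coc4cc(O)cc(O)c4c3=O)c(O)c2C[C@@H]1O | target

## Step count and risks

Total step count: 13. Longest linear sequence: 9 (steps 5 to 13, from 2,4-dihydroxybenzaldehyde). The aryne branch (steps 1 to 4) joins at step 12.

**1. Step 12 (Proposed new method).**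
- What may go wrong: the enolate may attack the aryne through carbon, followed by insertion into the C–CHO bond. The aryl anion may be protonated before it reaches the ester. Ethoxide may remove the formyl group.
- Fallback: known chemistry, the oxidative rearrangement of a chalcone. It sets out from aldehyde 16 and returns at 21.
- Purchased 2,4,6-trihydroxyacetophenone is benzylated twice (BnBr, K2CO3, acetone, reflux; the chelated hydroxyl stays free) to give 1-[2,4-bis(benzyloxy)-6-hydroxyphenyl]ethanone F1.
- Claisen–Schmidt condensation of this ketone with 16 (KOH, EtOH, rt) gives (E)-1-[2,4-bis(benzyloxy)-6-hydroxyphenyl]-3-[(3S)-3,5-bis(benzyloxy)-2,2-dimethylchroman-6-yl]prop-2-en-1-one F2.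
- Tl(NO3)3 (trivalent thallium) in MeOH–HC(OMe)3 at rt induces the oxidative 1,2-shift of the electron-rich ring B aryl group. This gives 1-[2,4-bis(benzyloxy)-6-hydroxyphenyl]-2-[(3S)-3,5-bis(benzyloxy)-2,2-dimethylchroman-6-yl]-3,3-dimethoxypropan-1-one F3, as a mixture of epimers at a centre that is lost again.
- HCl in MeOH at reflux closes ring C and gives 21.

**2. Step 11.**
- What may go wrong: hydride migration may compete with aryl migration, the deactivated aldehyde may add slowly so that the diazo ester decomposes, or the acid may cleave a benzyl ether.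
- Fallback: stepwise homologation and formylation. It sets out from 16 and returns at 18.
- Condensation of 16 with methyl (methylsulfanyl)methyl sulfoxide (benzyltrimethylammonium hydroxide, THF, reflux) gives (3S)-3,5-bis(benzyloxy)-2,2-dimethyl-6-[2-(methylsulfanyl)-2-(methylsulfinyl)ethenyl]chroman F4.
- HCl in EtOH converts it into ethyl 2-[(3S)-3,5-bis(benzyloxy)-2,2-dimethylchroman-6-yl]acetate F5.
- A crossed Claisen condensation with ethyl formate (NaH, THF, 0 °C to rt) gives 18.

**3. Step 13.**
- What may go wrong: the C2=C3 bond of ring C may be over-reduced while the hindered secondary benzyl ether is still being cleaved, or that ether may be cleaved incompletely.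
- Fallback: non-reductive Lewis-acid debenzylation. It sets out from 21 and goes directly to 22.
- Conditions are BCl3 with pentamethylbenzene as benzyl cation scavenger, CH2Cl2, −78 °C, then MeOH quench. The low temperature spares the tertiary alkyl aryl ether of ring D.

## Further compounds

F1 | step 12 | 1-[2,4-bis(benzyloxy)-6-hydroxyphenyl]ethanone | CC(=O)c1c(O)cc(OCc2ccccc2)cc1OCc1ccccc1
F2 | step 12 | (E)-1-[2,4-bis(benzyloxy)-6-hydroxyphenyl]-3-[(3S)-3,5-bis(benzyloxy)-2,2-dimethylchroman-6-yl]prop-2-en-1-one | CC1(C)Oc2ccc(/C=C/C(=O)c3c(O)cc(OCc4ccccc4)cc3OCc3ccccc3)c(OCc3ccccc3)c2C[C@@H]1OCc1ccccc1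
F3 | step 12 | 1-[2,4-bis(benzyloxy)-6-hydroxyphenyl]-2-[(3S)-3,5-bis(benzyloxy)-2,2-dimethylchroman-6-yl]-3,3-dimethoxypropan-1-one (epimers at C2 of the chain) | CC1(C)Oc2ccc(C(C(OC)OC)C(=O)c3c(O)cc(OCc4ccccc4)cc3OCc3ccccc3)c(OCc3ccccc3)c2C[C@@H]1OCc1ccccc1
F4 | step 11 | (3S)-3,5-bis(benzyloxy)-2,2-dimethyl-6-[2-(methylsulfanyl)-2-(methylsulfinyl)ethenyl]chroman (alkene and sulfoxide isomers) | CC1(C)Oc2ccc(C=C(SC)S(C)=O)c(OCc3ccccc3)c2C[C@@H]1OCc1ccccc1
F5 | step 11 | ethyl 2-[(3S)-3,5-bis(benzyloxy)-2,2-dimethylchroman-6-yl]acetate | CC1(C)Oc2ccc(CC(=O)OCC)c(OCc3ccccc3)c2C[C@@H]1OCc1ccccc1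
F0 | step 13 | none | none
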